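The chroman's dihydropyran ring is cut at its aryl C4a–C4 bond and its O1–C2 bond. C2 with both methyls, C3 and C4 form one isoprene unit, held by a phenol oxygen and the neighbouring ring carbon and remote from the quaternary C5 of the butenolide ring. A single acid-catalysed reaction of the para-substituted phenol with isoprene should forge both bonds, close that ring and deliver the target without touching the stereocentre. The precursor is the (R)-3-hydroxy-4-phenylbutenolide carrying CO2Me and a 4-hydroxybenzyl arm at C5, assembled by aldol–lactonisation, enantioselective phase-transfer benzylation and one global hydrogenolysis.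

Key step: step 6

Numbering note: butenolide positions follow furan-2(5H)-one (C2 lactone carbonyl, C3 enol carbon, C4 phenyl-bearing carbon, C5 quaternary stereocentre); in the systematic dihydrofuran-2-carboxylate names this stereocentre is C2, and it is R in the target (O > CO2Me > C=C > CH2Ar).

Assumption: the face of the furanolate left open by the chiral ammonium salt in step 4 cannot be predicted with certainty; both enantiomers of the catalyst are commercially available, and the one that gives the R ester is used.

Step 1
Reactants: 1 phenylpyruvic acid
Product: 2 methyl phenylpyruvate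
Conditions: MeI (1.2 equiv.), KHCO3 (1.2 equiv.), DMF, rt
Reagents that add atoms: iodomethane, CI
Why: Bicarbonate forms only the carboxylate, which is methylated by SN2 displacement on iodomethane (carboxylate O-alkylation), while the weakly acidic enol and benzylic C–H of the keto acid stay untouched.

Step 2
Reactants: 2 methyl phenylpyruvate; 3 methyl glyoxylate
Product: 5 methyl 4-hydroxy-5-oxo-3-phenyl-2,5-dihydrofuran-2-carboxylate (racemic), via aldol adduct 4 (not isolated)
Conditions: 3 (2 equiv., freshly distilled), DBU (1.1 equiv., added last), DMF, 0 °C to rt; then 1 M HCl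
Reagents that add atoms: none
Why: DBU generates the pyruvate enolate, whose benzylic carbon adds to the non-enolisable and far more electrophilic aldehyde of 3 (crossed aldol addition), after which the new hydroxyl closes onto the activated α-keto ester (5-exo-trig lactonisation with loss of methanol) and the ketone enolises into conjugation with the phenyl group; the C5 stereocentre formed here is racemic and is erased by deprotonation in step 4, so no control is needed.

Step 3
Reactants: 5 methyl 4-hydroxy-5-oxo-3-phenyl-2,5-dihydrofuran-2-carboxylate (racemic)
Product: 6 methyl 4-(benzyloxy)-5-oxo-3-phenyl-2,5-dihydrofuran-2-carboxylate (racemic)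
Conditions: BnBr (1.05 equiv.), K2CO3 (1.0 equiv.), acetone, rt
Reagents that add atoms: benzyl bromide, BrCc1ccccc1
Why: Williamson O-alkylation of the enol, which is far more acidic than the C5–H, so that one equivalent of carbonate and a near-stoichiometric amount of benzyl bromide should cap oxygen without benzylating C5.

Step 4
Reactants: 6 methyl 4-(benzyloxy)-5-oxo-3-phenyl-2,5-dihydrofuran-2-carboxylate (racemic); 7 4-(benzyloxy)benzyl bromide
Product: 8 methyl (R)-4-(benzyloxy)-2-[4-(benzyloxy)benzyl]-5-oxo-3-phenyl-2,5-dihydrofuran-2-carboxylate
Conditions: 7 (1.2 equiv.), 4,4-dibutyl-2,6-bis(3,4,5-trifluorophenyl)-4,5-dihydro-3H-dinaphtho[2,1-c:1',2'-e]azepinium bromide (2 mol%, enantiomer as required for the R ester), powdered K2CO3 (3 equiv.), toluene, 0 °C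
Reagents that add atoms: none
Why: Asymmetric phase-transfer alkylation: carbonate removes the doubly activated C5–H (α to the ester, γ to the lactone carbonyl), the planar furanolate enters toluene as a tight ion pair with the C2-symmetric chiral ammonium cation, and the benzylic bromide attacks C5 on the face the catalyst leaves open, creating the R quaternary centre and restoring the conjugated 4-phenylbutenolide; a benzyl ether is used on the arm's phenol because it withstands the base, unlike an aryl silyl ether, and can leave together with the enol benzyl ether.

Step 5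
Reactants: 8 methyl (R)-4-(benzyloxy)-2-[4-(benzyloxy)benzyl]-5-oxo-3-phenyl-2,5-dihydrofuran-2-carboxylate
Product: 9 methyl (R)-4-hydroxy-2-(4-hydroxybenzyl)-5-oxo-3-phenyl-2,5-dihydrofuran-2-carboxylate
Conditions: H2 (1 atm), 10% Pd/C, EtOAc–MeOH, rt
Reagents that add atoms: none
Why: Catalytic hydrogenolysis cleaves both benzylic C–O bonds (aryl and enol benzyl ethers), while the tetrasubstituted conjugated C3=C4 bond, the methyl ester and the quaternary C5 are not reduced, so the R configuration is carried through unchanged.

Step 6
Reactants: 9 methyl (R)-4-hydroxy-2-(4-hydroxybenzyl)-5-oxo-3-phenyl-2,5-dihydrofuran-2-carboxylate; 10 isoprene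
Product: 12 4'-dehydroxy aspernolide A [methyl (R)-2-[(2,2-dimethylchroman-6-yl)methyl]-4-hydroxy-5-oxo-3-phenyl-2,5-dihydrofuran-2-carboxylate], via ortho-prenylphenol 11 (not isolated)
Conditions: 10 (1.3 equiv., added slowly), AgOTf (10 mol%), anhydrous ClCH2CH2Cl, rt, sealed vessel, dark
Reagents that add atoms: none
Why: The silver triflate (or the triflic acid it releases) turns isoprene into the dimethylallyl cation, which alkylates the phenol ring of 9 at a carbon ortho to OH to give 11; protonation of the new trisubstituted alkene then gives a tertiary cation that the phenol oxygen traps. The closest known reaction type is the acid- or silver-triflate-catalysed chromanylation of para-substituted phenols with isoprene, a Friedel–Crafts alkylation followed by Markovnikov hydroalkoxylation, and the second stage is the familiar acid cyclisation of ortho-prenylphenols. The dihydropyran ring closes in a 6-endo-trig mode, oxygen attacking the CMe2 terminus. No stereocentre is formed, and the quaternary C5 of the butenolide, bearing no hydrogen, cannot epimerise under acid. Site selectivity rests on the substrate: the para position is blocked and the two ortho positions are equivalent, the C4 phenyl is deactivated by conjugation with the lactone, and the enol's only nucleophilic carbon (C4) is fully substituted, while any enol O-prenyl ether should re-ionise under the acid. Further alkylation at C8 of the product chroman is held back by slow addition of only a slight excess of isoprene.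

Compound list
1 | phenylpyruvic acid (2-oxo-3-phenylpropanoic acid) | O=C(O)C(=O)Cc1ccccc1 | starting material
2 | methyl phenylpyruvate (methyl 2-oxo-3-phenylpropanoate, drawn as the keto form) | COC(=O)C(=O)Cc1ccccc1 | intermediate
3 | methyl glyoxylate | COC(=O)C=O | starting material
4 | dimethyl 2-hydroxy-4-oxo-3-phenylpentanedioate (aldol adduct, diastereomer mixture, formed in situ) | COC(=O)C(O)C(c1ccccc1)C(=O)C(=O)OC | intermediate
5 | methyl 4-hydroxy-5-oxo-3-phenyl-2,5-dihydrofuran-2-carboxylate (racemic) | COC(=O)C1OC(=O)C(O)=C1c1ccccc1 | intermediate
6 | methyl 4-(benzyloxy)-5-oxo-3-phenyl-2,5-dihydrofuran-2-carboxylate (racemic) | COC(=O)C1OC(=O)C(OCc2ccccc2)=C1c1ccccc1 | intermediate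
7 | 4-(benzyloxy)benzyl bromide [1-(benzyloxy)-4-(bromomethyl)benzene] | BrCc1ccc(OCc2ccccc2)cc1 | starting material
8 | methyl (R)-4-(benzyloxy)-2-[4-(benzyloxy)benzyl]-5-oxo-3-phenyl-2,5-dihydrofuran-2-carboxylate | COC(=O)[C@]1(Cc2ccc(OCc3ccccc3)cc2)OC(=O)C(OCc2ccccc2)=C1c1ccccc1 | intermediate
9 | methyl (R)-4-hydroxy-2-(4-hydroxybenzyl)-5-oxo-3-phenyl-2,5-dihydrofuran-2-carboxylate | COC(=O)[C@]1(Cc2ccc(O)cc2)OC(=O)C(O)=C1c1ccccc1 | intermediate
10 | isoprene (2-methylbuta-1,3-diene) | C=CC(C)=C | starting material
11 | methyl (R)-4-hydroxy-2-[4-hydroxy-3-(3-methylbut-2-en-1-yl)benzyl]-5-oxo-3-phenyl-2,5-dihydrofuran-2-carboxylate (ortho-prenylphenol, formed in situ) | COC(=O)[C@]1(Cc2ccc(O)c(CC=C(C)C)c2)OC(=O)C(O)=C1c1ccccc1 | intermediate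
12 | 4'-dehydroxy aspernolide A, methyl (R)-2-[(2,2-dimethylchroman-6-yl)methyl]-4-hydroxy-5-oxo-3-phenyl-2,5-dihydrofuran-2-carboxylate | COC(=O)[C@]1(Cc2ccc3c(c2)CCC(C)(C)O3)OC(=O)C(O)=C1c1ccccc1 | target

Total step count: 6. Longest linear sequence: 6 steps (1 → 2 → 5 → 6 → 8 → 9 → 12).

Steps most likely to fail

Step 6. Cationic oligomerisation of isoprene and repeated ring alkylation may outpace the single ortho C-alkylation and ring closure, or the acid may be tied up by the enol–lactone chelate so that conversion stalls. The fallback sets out from 9 and returns at 12, replacing cation chemistry by a condensation–electrocyclisation. Heating 9 with 3-methylbut-2-enal (CC(C)=CC=O) and phenylboronic acid in toluene–propionic acid, with azeotropic removal of water, should effect the boron-templated ortho-condensation and oxa-6π ring closure known for simple phenols. This should give the 2H-chromene methyl (R)-2-[(2,2-dimethyl-2H-chromen-6-yl)methyl]-4-hydroxy-5-oxo-3-phenyl-2,5-dihydrofuran-2-carboxylate F1. Hydrogenation of its disubstituted styrenyl C3=C4 bond (H2, Pd/C, EtOAc) should then give 12, leaving the tetrasubstituted enol double bond alone.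

Step 4. Facial discrimination within the ammonium–furanolate ion pair may be poor, or an uncatalysed background alkylation may erode it. The fallback sets out from 6 (with 7) and returns at 8, trading asymmetric catalysis for resolution. Alkylation with Bu4NBr (10 mol%) and K2CO3 in toluene should give the racemate methyl 4-(benzyloxy)-2-[4-(benzyloxy)benzyl]-5-oxo-3-phenyl-2,5-dihydrofuran-2-carboxylate F2. The enantiomers would be separated by preparative chromatography on a polysaccharide chiral stationary phase; the R half is 8 and the mirror-image half is set aside.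

Step 2. Self-aldol condensation of the pyruvate ester under base, or base-induced oligomerisation of the glyoxylate, may compete with the crossed addition. The fallback sets out from 2 (with 3) and returns at 5, and it avoids any free enolate. Silylation of 2 (TMSCl, Et3N, CH2Cl2, 0 °C) should give methyl (Z)-3-phenyl-2-[(trimethylsilyl)oxy]prop-2-enoate F3. A Mukaiyama aldol addition of F3 to 3 (TMSOTf 10 mol%, CH2Cl2, −78 °C) should give dimethyl 4-oxo-3-phenyl-2-[(trimethylsilyl)oxy]pentanedioate F4. Treatment of F4 with p-TsOH·H2O in toluene at 60 °C should remove the silyl group to give adduct 4 and close the lactone to 5.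

Further compounds
F1 | step 6 | methyl (R)-2-[(2,2-dimethyl-2H-chromen-6-yl)methyl]-4-hydroxy-5-oxo-3-phenyl-2,5-dihydrofuran-2-carboxylate | COC(=O)[C@]1(Cc2ccc3c(c2)C=CC(C)(C)O3)OC(=O)C(O)=C1c1ccccc1
F2 | step 4 | methyl 4-(benzyloxy)-2-[4-(benzyloxy)benzyl]-5-oxo-3-phenyl-2,5-dihydrofuran-2-carboxylate (racemate) | COC(=O)C1(Cc2ccc(OCc3ccccc3)cc2)OC(=O)C(OCc2ccccc2)=C1c1ccccc1
F3 | step 2 | methyl (Z)-3-phenyl-2-[(trimethylsilyl)oxy]prop-2-enoate | COC(=O)/C(O[Si](C)(C)C)=C/c1ccccc1
F4 | step 2 | dimethyl 4-oxo-3-phenyl-2-[(trimethylsilyl)oxy]pentanedioate | COC(=O)C(O[Si](C)(C)C)C(c1ccccc1)C(=O)C(=O)OC
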